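The route cuts ring B (the pyran) from ring A at O1–C8a and C4–C4a, together with the O1–C2 bond. Ring B is fused at the neighbouring carbons C4a and C8a, and its other four ring atoms (O1, C2, C3, C4) plus the two methyls on C2 map onto 3-methylbut-2-enal. An aryne spanning C4a≡C8a can therefore take up the enal in one operation: C=O addition, benzoxete opening and oxa-6π closure give the complete 2H-chromene. The precursor is a 2-(trimethylsilyl)aryl triflate that already carries the C7 prenyl ether and a bromine at the future C5, which steers the regiochemistry and later anchors the 4-hydroxyphenethyl chain.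

Key step: step 3

Assumption: atoms are numbered as in 2H-chromene (O1, C2, C3, C4, C4a, C5 to C8, C8a), ring A is the benzo ring and ring B the pyran ring; the target has no stereocentre and no stereogenic double bond, so no stereocontrol is required.

Step 1
Reactants: 1 2,6-dibromobenzene-1,4-diol
Product: 6 2-bromo-4-hydroxy-6-(trimethylsilyl)phenyl trifluoromethanesulfonate, via bis(trimethylsilyl) ether 2 (not isolated), via aryllithium 3 (not isolated), via lithium phenolate 4 (not isolated), via silyl ether triflate 5 (not isolated)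
Conditions: HMDS, THF, 65 °C, then evaporate; n-BuLi (1.05 equiv), THF, −78 °C; Tf2O, −78 °C; aq NaHCO3, then 1 M HCl, THF/H2O, rt
Reagents that add atoms: hexamethyldisilazane, C[Si](C)(C)N[Si](C)(C)C; trifluoromethanesulfonic anhydride, O=S(=O)(OS(=O)(=O)C(F)(F)F)C(F)(F)F
Why: Exhaustive O-silylation, bromine–lithium exchange at one of the two equivalent bromines and a 1,3 O-to-C silyl shift (retro-Brook rearrangement) should give phenolate 4, whose O-triflation and hydrolysis of the labile aryl O-silyl ether leave the 4-hydroxyl as the only free oxygen, so the two ring oxygens are told apart without any selective alkylation.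

Step 2
Reactants: 6 2-bromo-4-hydroxy-6-(trimethylsilyl)phenyl trifluoromethanesulfonate; 7 1-bromo-3-methylbut-2-ene
Product: 8 2-bromo-4-(3-methylbut-2-enyloxy)-6-(trimethylsilyl)phenyl trifluoromethanesulfonate
Conditions: K2CO3, acetone, rt
Reagents that add atoms: none
Why: Williamson ether synthesis (SN2 at the primary allylic bromide) on the sole phenol, under a carbonate base that is not silicophilic enough at room temperature to release the aryne or attack the triflate.

Step 3
Reactants: 8 2-bromo-4-(3-methylbut-2-enyloxy)-6-(trimethylsilyl)phenyl trifluoromethanesulfonate; 9 3-methylbut-2-enal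
Product: 13 5-bromo-2,2-dimethyl-7-(3-methylbut-2-enyloxy)-2H-chromene, via aryne 10 (not isolated), via benzoxete 11 (not isolated), via o-quinone methide 12 (not isolated)
Conditions: CsF (3 equiv), 9 (5 equiv), MeCN, rt to 50 °C
Reagents that add atoms: none
Why: Fluoride attacks silicon and the resulting aryl anion expels triflate to give aryne 10 (C4a≡C8a); the carbonyl oxygen of 9 adds to C8a while the developing C4a anion closes onto the carbonyl carbon, giving benzoxete 11 in a formal [2+2] cycloaddition. Strain-driven 4π ring opening of 11 breaks the O–C4 bond and gives o-quinone methide 12, which carries a 2-methylprop-1-enyl group on C4. Ring B is then closed by a thermal, disrotatory oxa-6π electrocyclisation of the O1=C8a–C4a=C4–C3=C2 triene (O1–C2 bond), which restores the aromaticity of ring A. The closest known reaction type is the fluoride-triggered insertion of arynes into the C=O bond of aldehydes and formamides, which with enals ends in 2H-chromenes. No stereocentre is formed; the selectivity needed is regiochemical (oxygen at C8a, carbon at C4a), and the C5 bromine secures it, because its inductive pull distorts the aryne so that C8a is the more electrophilic terminus and the negative charge builds up at C4a next to bromine, a bias that should outweigh the small opposite bias of the remote C7 ether. The bromine also disfavours the quinone methide geometry in which the alkenyl group points toward C5, so the isomer able to cyclise is preferred, and excess enal with slow aryne release from sparingly soluble CsF should suppress capture of 12 by a second aryne.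

Step 4
Reactants: 13 5-bromo-2,2-dimethyl-7-(3-methylbut-2-enyloxy)-2H-chromene; 14 4-acetoxystyrene
Product: 17 4-{2-[2,2-dimethyl-7-(3-methylbut-2-enyloxy)-2H-chromen-5-yl]ethyl}phenol, via alkylborane 15 (not isolated), via coupled acetate 16 (not isolated)
Conditions: 14 (1.6 equiv), 9-BBN (1.5 equiv), THF, 0 °C to rt; then 13, Pd(OAc)2 (5 mol %), SPhos (10 mol %), 3 M aq K3PO4, THF, 60 °C; then 2 M aq NaOH, MeOH, rt; aq NH4Cl
Reagents that add atoms: none
Why: Anti-Markovnikov hydroboration of the styrene with 9-BBN, B-alkyl Suzuki–Miyaura coupling of 15 with the C5 bromide at zerovalent palladium and saponification of the aryl acetate are all standard; the styrene is used in slight excess over 9-BBN so that no B–H is left for the prenyl or chromene double bonds, and any acetate already cleaved by the aqueous phosphate converges on 17 in the hydroxide stage.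

Compound list
1 | 2,6-dibromobenzene-1,4-diol | Oc1cc(Br)c(O)c(Br)c1 | starting material
2 | 1,3-dibromo-2,5-bis(trimethylsilyloxy)benzene | C[Si](C)(C)Oc1cc(Br)c(O[Si](C)(C)C)c(Br)c1 | intermediate
3 | [3-bromo-2,5-bis(trimethylsilyloxy)phenyl]lithium | [Li]c1cc(O[Si](C)(C)C)cc(Br)c1O[Si](C)(C)C | intermediate
4 | lithium 2-bromo-6-(trimethylsilyl)-4-(trimethylsilyloxy)phenolate | [Li]Oc1c(Br)cc(O[Si](C)(C)C)cc1[Si](C)(C)C | intermediate
5 | 2-bromo-6-(trimethylsilyl)-4-(trimethylsilyloxy)phenyl trifluoromethanesulfonate | C[Si](C)(C)Oc1cc(Br)c(OS(=O)(=O)C(F)(F)F)c([Si](C)(C)C)c1 | intermediate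
6 | 2-bromo-4-hydroxy-6-(trimethylsilyl)phenyl trifluoromethanesulfonate | Oc1cc(Br)c(OS(=O)(=O)C(F)(F)F)c([Si](C)(C)C)c1 | intermediate
7 | 1-bromo-3-methylbut-2-ene (prenyl bromide) | CC(C)=CCBr | starting material
8 | 2-bromo-4-(3-methylbut-2-enyloxy)-6-(trimethylsilyl)phenyl trifluoromethanesulfonate | CC(C)=CCOc1cc(Br)c(OS(=O)(=O)C(F)(F)F)c([Si](C)(C)C)c1 | intermediate
9 | 3-methylbut-2-enal | CC(C)=CC=O | starting material
10 | 3-bromo-5-(3-methylbut-2-enyloxy)-1,2-didehydrobenzene (aryne, triple bond between the future C8a and C4a) | CC(C)=CCOC1=CC#CC(Br)=C1 | intermediate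
11 | 3-bromo-2-(2-methylprop-1-enyl)-5-(3-methylbut-2-enyloxy)-2H-benzo[b]oxete (racemic, transient) | CC(C)=CCOc1cc(Br)c2c(c1)OC2C=C(C)C | intermediate
12 | 3-bromo-2-(3-methylbut-2-enylidene)-5-(3-methylbut-2-enyloxy)cyclohexa-3,5-dien-1-one, alkenyl chain on the carbonyl side of the exocyclic double bond | CC(C)=CCOC1=CC(=O)/C(=C\C=C(C)C)C(Br)=C1 | intermediate
13 | 5-bromo-2,2-dimethyl-7-(3-methylbut-2-enyloxy)-2H-chromene | CC(C)=CCOc1cc(Br)c2c(c1)OC(C)(C)C=C2 | intermediate
14 | 4-acetoxystyrene (4-ethenylphenyl acetate) | CC(=O)Oc1ccc(C=C)cc1 | starting material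
15 | 4-[2-(9-borabicyclo[3.3.1]nonan-9-yl)ethyl]phenyl acetate | CC(=O)Oc1ccc(CCB2C3CCCC2CCC3)cc1 | intermediate
16 | 4-{2-[2,2-dimethyl-7-(3-methylbut-2-enyloxy)-2H-chromen-5-yl]ethyl}phenyl acetate | CC(=O)Oc1ccc(CCc2cc(OCC=C(C)C)cc3OC(C)(C)C=Cc23)cc1 | intermediate
17 | 4-{2-[2,2-dimethyl-7-(3-methylbut-2-enyloxy)-2H-chromen-5-yl]ethyl}phenol | CC(C)=CCOc1cc(CCc2ccc(O)cc2)c2c(c1)OC(C)(C)C=C2 | target

Total step count: 4. Longest linear sequence: 4 steps (1 to 6 to 8 to 13 to 17).

Steps most likely to fail

Step 3. The enal oxygen is a weak nucleophile, so the aryne may be diverted into ene reactions with allylic C–H bonds or into addition to the quinone methide before the insertion takes place. The fallback sets out from 8 and comes back at 13. Aryne 10 is released with CsF in DMF as the solvent, so that the more nucleophilic and far more concentrated formamide oxygen adds to C8a under the same bromine control. This should give 3-bromo-N,N-dimethyl-5-(3-methylbut-2-enyloxy)-2H-benzo[b]oxet-2-amine F1, which is not isolated and is hydrolysed on aqueous work-up to 2-bromo-6-hydroxy-4-(3-methylbut-2-enyloxy)benzaldehyde F2. Addition of 2-methylprop-1-enylmagnesium bromide (2.2 equiv, THF, 0 °C) to F2 should give racemic 3-bromo-2-(1-hydroxy-3-methylbut-2-enyl)-5-(3-methylbut-2-enyloxy)phenol F3. Warming F3 in toluene with a trace of pyridinium p-toluenesulfonate should dehydrate it to quinone methide 12, which closes to 13.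

Step 1. Silyl groups may scramble between the 4-O-silyl ether and the aryllithium or phenolate, or the second bromine may also exchange, so that triflation no longer falls cleanly on the 1-oxygen. The fallback sets out from 1 and comes back at 8, bypassing 6 and step 2. Both hydroxyls of 1 are deprotonated (NaH, 2.2 equiv, DMF, 0 °C) and one equivalent of 7 is added. The unhindered, more basic 4-oxide should be alkylated in preference to the flanked, less basic 1-oxide, giving 2,6-dibromo-4-(3-methylbut-2-enyloxy)phenol F4. HMDS (THF, 65 °C) then gives [2,6-dibromo-4-(3-methylbut-2-enyloxy)phenoxy]trimethylsilane F5. n-BuLi (THF, −78 °C) gives [3-bromo-5-(3-methylbut-2-enyloxy)-2-(trimethylsilyloxy)phenyl]lithium F6, which undergoes the retro-Brook shift to lithium 2-bromo-4-(3-methylbut-2-enyloxy)-6-(trimethylsilyl)phenolate F7. Tf2O at −78 °C converts F7 into 8.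

Step 4. Zerovalent palladium may ionise the allylic aryl ether with loss of the prenyl group, or transmetalation of the alkylborane may be slow enough for protodeboronation and β-hydride elimination to compete. The fallback is palladium-free, sets out from 13 and comes back at 17. Magnesium insertion (Mg turnings, LiCl, THF) should give [2,2-dimethyl-7-(3-methylbut-2-enyloxy)-2H-chromen-5-yl]magnesium bromide F8. Commercial 4-(2-bromoethyl)phenol (Oc1ccc(CCBr)cc1) is silylated (TBSCl, imidazole, DMF) to [4-(2-bromoethyl)phenoxy](tert-butyl)dimethylsilane F9. Copper-catalysed coupling of the Grignard reagent F8 with the primary bromide F9 (catalytic Li2CuCl4, THF, 0 °C) should give tert-butyl(4-{2-[2,2-dimethyl-7-(3-methylbut-2-enyloxy)-2H-chromen-5-yl]ethyl}phenoxy)dimethylsilane F10. Tetrabutylammonium fluoride (THF, 0 °C) then releases 17.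

Further compounds
F1 | step 3 | 3-bromo-N,N-dimethyl-5-(3-methylbut-2-enyloxy)-2H-benzo[b]oxet-2-amine (racemic, transient) | CC(C)=CCOc1cc(Br)c2c(c1)OC2N(C)C
F2 | step 3 | 2-bromo-6-hydroxy-4-(3-methylbut-2-enyloxy)benzaldehyde | CC(C)=CCOc1cc(O)c(C=O)c(Br)c1
F3 | step 3 | 3-bromo-2-(1-hydroxy-3-methylbut-2-enyl)-5-(3-methylbut-2-enyloxy)phenol (racemic) | CC(C)=CCOc1cc(O)c(C(O)C=C(C)C)c(Br)c1
F4 | step 1 | 2,6-dibromo-4-(3-methylbut-2-enyloxy)phenol | CC(C)=CCOc1cc(Br)c(O)c(Br)c1
F5 | step 1 | [2,6-dibromo-4-(3-methylbut-2-enyloxy)phenoxy]trimethylsilane | CC(C)=CCOc1cc(Br)c(O[Si](C)(C)C)c(Br)c1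
F6 | step 1 | [3-bromo-5-(3-methylbut-2-enyloxy)-2-(trimethylsilyloxy)phenyl]lithium | [Li]c1cc(OCC=C(C)C)cc(Br)c1O[Si](C)(C)C
F7 | step 1 | lithium 2-bromo-4-(3-methylbut-2-enyloxy)-6-(trimethylsilyl)phenolate | [Li]Oc1c(Br)cc(OCC=C(C)C)cc1[Si](C)(C)C
F8 | step 4 | [2,2-dimethyl-7-(3-methylbut-2-enyloxy)-2H-chromen-5-yl]magnesium bromide | Br[Mg]c1cc(OCC=C(C)C)cc2OC(C)(C)C=Cc12
F9 | step 4 | [4-(2-bromoethyl)phenoxy](tert-butyl)dimethylsilane | CC(C)(C)[Si](C)(C)Oc1ccc(CCBr)cc1
F10 | step 4 | tert-butyl(4-{2-[2,2-dimethyl-7-(3-methylbut-2-enyloxy)-2H-chromen-5-yl]ethyl}phenoxy)dimethylsilane | CC(C)=CCOc1cc(CCc2ccc(O[Si](C)(C)C(C)(C)C)cc2)c2c(c1)OC(C)(C)C=C2
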